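The earlier runs and the new flask are simulated for substances that don't exist, noise included.

The target in this flask shares its starting material with the homo product, with c(starting material) = 0.30 M charged in 3 portions 12 min apart over 0.450 M of solid partner. The maple and ash runs bracket that charge.

| flask | starting material | solid partner | remark | time |
|---|---|---|---|---|
| maple | 0.20 M (in portions, 3) | 0.45 M | run made earlier; portions every 12 min |  |
| ash | 0.45 M (in portions, 3) | 0.45 M | run made earlier; portions every 12 min |  |
| flask | 0.30 M (in portions, 3) | 0.450 M | the portions of starting material follow each other after 12 min, the first at the start | 20 h |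

| run | time / h | starting material / % | target / % | homo product / % |
|---|---|---|---|---|
| maple | 1.33 | 71.1 | 0 | 0.9 |
| maple | 4.00 | 57.3 | 2.4 | 8.5 |
| maple | 6.00 | 52.5 | 4.7 | 13.2 |
| maple | 10.0 | 40.6 | 14.1 | 20.8 |
| maple | 15.0 | 29.3 | 24.9 | 25.5 |
| maple | 20.0 | 19.9 | 37.4 | 28.7 |
| maple | 25.0 | 12.6 | 45.0 | 29.0 |
| ash | 2.00 | 64.4 | 0 | 5.4 |
| ash | 3.00 | 58.2 | 0.6 | 11.2 |
| ash | 4.00 | 54.4 | 2.3 | 16.6 |
| ash | 6.00 | 46.5 | 4.6 | 25.3 |
| ash | 10.0 | 35.6 | 9.4 | 35.7 |
| ash | 15.0 | 24.5 | 17.8 | 41.7 |
| ash | 25.0 | 10.4 | 31.9 | 47.4 |

(standard deviation of a reading: 0.5 percentage points)

- percentages count the starting material that a species holds: one homo product counts as two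
- solid, in amounts per volume of the solution: solid partner
- the numbers in the tables scatter by 0.5 percentage points (one standard deviation)
- at the start none of the solid partner is in solution

* part of the starting material gone at 20 h
* the target standing at 20 h, as a percentage of the starting material charged
* the homo product standing at 20 h, as a percentage of the starting material charged
* amount of target if the flask were left three thousand times as long, in percent of the starting material charged

Take the main step by itself first, so that whatever starting material goes becomes target. Maple holds 19.9% of starting material at 20.0 h. Ash, by the geometric mean of its readings at 15.0 h and 25.0 h, holds about 16.0%. Reckoning along the charge leaves 18.3% in this flask, so conversion and target would both be 81.7%.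

Now add the homo product. The crossing charge, the charge at which target and homo product would stand equal at a given time, is read from a run as its charge times target over homo product. At 15.0 h maple gives 0.195 M and ash 0.192 M; at 25.0 h they give 0.310 M and 0.303 M. The two runs read close to each other at both of these times. Maple's reading at 20.0 h is 0.261 M. This flask's charge lies above it, so homo product is reckoned above target; their ratio, the selectivity, homo product over target, is charge over crossing charge, 1.15, and target falls to 38.0%.

Last comes the unseen pool. Maple's balance at 20.0 h misses 14.0%. Carried over to this flask, that lowers target to 31.5% and puts homo product at 36.2%.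

The forecast reads conversion 82%, target 31.5%, homo product 36.5%, and long-left target 59%, taking the target as stable and the missing share as what “sits unseen in an intermediate”. Its homo product stands 0.30 percentage points above this reckoning.

The flask gives conversion 81.7%, target 32.0%, homo product 36.7% and long-left target 54.7%, each forecast number inside its margin.

    starting material ⇌ open intermediate (K = 0.620, k = 0.460 /h)
    fresh partner → second intermediate (k = 0.840 /h)
    open intermediate + second intermediate → target (k = 0.770 /M/h)
    2 open intermediate → homo product (k = 0.690 /M/h)
    solid partner ⇌ fresh partner, rate k5*(cs5 - [fresh partner]) while solid is left; crystals form when [fresh partner] > cs5 (solubility = 0.160 M, k = 0.150 /h)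
    target ⇌ isomer of the product (K = 0.120, k = 0.370 /h)

The flask's isomer of the product holds 3.77% at 20.0 h and 6.57% at 200 h, beside a gap of 4.3 points between forecast and flask in long-left target. The crossing charge gave this flask a selectivity of 1.15, and the flask stands at 1.15. The neighbour flask, the same flask with 0.51 M of starting material, gets 1.95 from the crossing charge and reads 2.00.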